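## Retrosynthetic overview

1. Structural handle: in ring A the C7 hydroxyl is para to C4a. Removing O1 from C8a therefore leaves a 4-alkylphenol whose two ortho carbons (future C6 and C8) are equivalent, so O-prenylation followed by an aromatic Claisen rearrangement places the 1,1-dimethylallyl group with no regiochemical choice.
2. O1–C8a is the key disconnection. Ring A is dearomatised to a para-quinol (oxygen on C4a), the free (S)-C2 carbinol closes ring C by oxa-Michael addition to C8a, and loss of the C4a oxygen rebuilds ring A. MOM removal ends the route.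
3. C2 is set by Ru/TsDPEN transfer hydrogenation of a 1,3-diarylpropan-1-one, which is cut at C1'–C2 into a ring B aryllithium and a ring A Weinreb amide.
4. Ring B comes from 3,5-dibromosalicylaldehyde by Dakin oxidation, MOM protection and two site-selective lithiation/prenylation events: Br–Li exchange next to OMOM for C5', then deprotonation between Br and OMOM for C2'. The last bromine is kept for the coupling.
5. Ring order: rings A and B are bought as arenes. Ring C is the only ring made, in the same step that restores ring A.

Key step: step 13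

Remark: flavan numbering is used (O1, C2–C4, C4a, C5–C8, C8a; ring B primed). The stereocentre in the target string reads as 2S. The quinols and the bicyclic intermediates are carried as mixtures at C4a (and C8a), so those centres are left open in the SMILES.

## Route

Step 1
Reactants: 1 methyl 3-(4-hydroxyphenyl)propanoate; 2 prenyl bromide (1-bromo-3-methylbut-2-ene)
Product: 3 methyl 3-{4-[(3-methylbut-2-en-1-yl)oxy]phenyl}propanoate
Conditions: K2CO3, acetone, reflux
Reagents that add atoms: prenyl bromide 2, CC(C)=CCBr
Why: Williamson ether synthesis, in which the potassium phenoxide displaces bromide at the primary allylic carbon (SN2) under conditions too mild to touch the methyl ester and polar enough to favour O- over C-alkylation.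

Step 2
Reactants: 3 methyl 3-{4-[(3-methylbut-2-en-1-yl)oxy]phenyl}propanoate
Product: 5 methyl 3-[4-hydroxy-3-(2-methylbut-3-en-2-yl)phenyl]propanoate, via ortho-dienone 4 (not isolated)
Conditions: PhNEt2, 200 °C, sealed vessel, Ar, short heating
Reagents that add atoms: none
Why: Aromatic Claisen rearrangement, a [3,3]-sigmatropic shift that turns the allyl unit round so that its tertiary carbon bonds to the ring, can only end at one of the two equivalent ortho carbons because the para carbon carries the side chain, and tautomerisation of 4 then restores the phenol while the basic solvent and short heating should hold back later acid- or heat-driven changes of the ortho-allylphenol.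

Step 3
Reactants: 5 methyl 3-[4-hydroxy-3-(2-methylbut-3-en-2-yl)phenyl]propanoate
Product: 6 3-[4-hydroxy-3-(2-methylbut-3-en-2-yl)phenyl]-N-methoxy-N-methylpropanamide
Conditions: MeNHOMe·HCl (2 equiv), iPrMgCl (5 equiv), THF, −20 to 0 °C; aq NH4Cl
Reagents that add atoms: N,O-dimethylhydroxylamine hydrochloride, CNOC.Cl
Why: Weinreb amide formation by aminolysis of the ester with the chloromagnesium amide made in the flask, the extra iPrMgCl merely holding the phenol as its magnesium salt, and the bulky Grignard reagent should not add to the amide at this temperature.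

Step 4
Reactants: 7 3,5-dibromo-2-hydroxybenzaldehyde
Product: 9 3,5-dibromobenzene-1,2-diol, via aryl formate 8 (not isolated)
Conditions: 30% aq H2O2, aq NaOH, 0 °C to rt; then aq HCl
Reagents that add atoms: hydrogen peroxide, OO
Why: Dakin oxidation, in which hydroperoxide adds to the aldehyde, the electron-rich ortho-phenoxide ring migrates from carbon to oxygen and formate 8 is saponified in the same medium, so the formyl carbon is replaced by the second catechol oxygen exactly where it is needed.

Step 5
Reactants: 9 3,5-dibromobenzene-1,2-diol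
Product: 10 1,5-dibromo-2,3-bis(methoxymethoxy)benzene
Conditions: MOMCl, iPr2NEt, CH2Cl2, 0 °C to rt
Reagents that add atoms: chloromethyl methyl ether, COCCl
Why: O-alkylation of both phenols with the highly reactive α-chloro ether gives acetal ethers that withstand organolithiums, formate reduction, PhI(OAc)2 and fluoride and that steer both later metalations.

Step 6
Reactants: 10 1,5-dibromo-2,3-bis(methoxymethoxy)benzene; 2 prenyl bromide
Product: 12 5-bromo-1,2-bis(methoxymethoxy)-3-(3-methylbut-2-en-1-yl)benzene, via aryllithium 11 (not isolated)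
Conditions: n-BuLi (1.0 equiv), Et2O, −78 °C; CuBr·SMe2 (10 mol %), 2, −78 to 0 °C
Reagents that add atoms: prenyl bromide 2, CC(C)=CCBr
Why: Bromine–lithium exchange should take place at the bromine next to an OMOM group because that aryllithium is stabilised by chelation and by the inductive pull of the neighbouring oxygen (and any other aryllithium can equilibrate to it by further exchange), and copper-catalysed allylic substitution at the unhindered primary carbon of 2 then installs the future C5' prenyl group.

Step 7
Reactants: 12 5-bromo-1,2-bis(methoxymethoxy)-3-(3-methylbut-2-en-1-yl)benzene; 2 prenyl bromide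
Product: 14 1-bromo-3,4-bis(methoxymethoxy)-2,5-bis(3-methylbut-2-en-1-yl)benzene, via aryllithium 13 (not isolated)
Conditions: LiN(iPr)2 (1.2 equiv), THF, −78 °C; CuBr·SMe2 (10 mol %), 2, −78 to −30 °C
Reagents that add atoms: prenyl bromide 2, CC(C)=CCBr
Why: Directed ortho-metalation with a non-nucleophilic amide base, which leaves the C–Br bond alone, should remove the most acidic ring hydrogen, the one flanked by bromine and OMOM, and trapping with 2 at low temperature (before LiBr can be lost) fills the future C2' position.

Step 8
Reactants: 6 3-[4-hydroxy-3-(2-methylbut-3-en-2-yl)phenyl]-N-methoxy-N-methylpropanamide; 14 1-bromo-3,4-bis(methoxymethoxy)-2,5-bis(3-methylbut-2-en-1-yl)benzene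
Product: 18 1-[3,4-bis(methoxymethoxy)-2,5-bis(3-methylbut-2-en-1-yl)phenyl]-3-[4-hydroxy-3-(2-methylbut-3-en-2-yl)phenyl]propan-1-one, via sodium phenoxide 15 (not isolated), via aryllithium 16 (not isolated), via tetrahedral adduct 17 (not isolated)
Conditions: 6, NaH (1.05 equiv), THF, 0 °C; 14, n-BuLi (1.05 equiv), THF, −78 °C; 15 added to 16, −78 to 0 °C; aq NH4Cl
Reagents that add atoms: none
Why: Weinreb ketone synthesis, in which the phenol is first masked as its sodium salt so that no aryllithium is wasted, 16 from bromine–lithium exchange adds once to the amide, and chelated adduct 17 survives until the quench and so prevents a second addition.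

Step 9
Reactants: 18 the diarylpropanone
Product: 19 4-{(3S)-3-[3,4-bis(methoxymethoxy)-2,5-bis(3-methylbut-2-en-1-yl)phenyl]-3-hydroxypropyl}-2-(2-methylbut-3-en-2-yl)phenol
Conditions: RuCl(p-cymene)[(S,S)-TsDPEN] (1–2 mol %), HCO2H–Et3N (5:2), EtOAc, 40 °C
Reagents that add atoms: none
Why: Noyori–Ikariya asymmetric transfer hydrogenation, in which the (S,S)-diamine complex passes hydride and proton to the carbonyl group through a six-membered outer-sphere transition state with ring B held under the cymene ligand by a CH–π contact, should deliver hydride to the Re face and set C2 as S, while isolated alkenes, MOM ethers and the phenol are not touched and loss of CO2 makes the reduction irreversible.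

Step 10
Reactants: 19 the (S)-carbinol phenol
Product: 21 4-{(3S)-3-[3,4-bis(methoxymethoxy)-2,5-bis(3-methylbut-2-en-1-yl)phenyl]-3-[(tert-butyldimethylsilyl)oxy]propyl}-2-(2-methylbut-3-en-2-yl)phenol, via bis-silyl ether 20 (not isolated)
Conditions: TBSCl (3 equiv), imidazole, DMAP (cat.), DMF, 40 °C; work-up; crude 20, K2CO3 (cat.), MeOH–THF, rt
Reagents that add atoms: tert-butyldimethylsilyl chloride, CC(C)(C)[Si](C)(C)Cl
Why: Exhaustive silylation followed by selective methanolysis works because an aryl silyl ether gives up a phenoxide leaving group under mild base whereas the secondary alkyl silyl ether does not, which leaves the carbinol masked (needed so that it cannot attack C4a in step 11) and the phenol free without touching C2.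

Step 11
Reactants: 21 the O-silylated (S)-carbinol phenol
Product: 22 4-{(3S)-3-[3,4-bis(methoxymethoxy)-2,5-bis(3-methylbut-2-en-1-yl)phenyl]-3-[(tert-butyldimethylsilyl)oxy]propyl}-4-hydroxy-2-(2-methylbut-3-en-2-yl)cyclohexa-2,5-dien-1-one (both C4a epimers)
Conditions: PhI(OAc)2 (1.1 equiv), MeCN–H2O (4:1), 0 °C, dilute
Reagents that add atoms: water, O
Why: Oxidative dearomatisation of a 4-alkylphenol with the trivalent iodine reagent, in which the phenol binds to iodine, iodobenzene leaves and water attacks the para carbon C4a (one ortho carbon being blocked by the tert-alkyl group, which also stabilises the dienone against dimerisation), should give the para-quinol as a mixture of C4a epimers that is of no consequence because this centre is erased in step 13.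

Step 12
Reactants: 22 the silylated para-quinol
Product: 23 4-{(3S)-3-[3,4-bis(methoxymethoxy)-2,5-bis(3-methylbut-2-en-1-yl)phenyl]-3-hydroxypropyl}-4-hydroxy-2-(2-methylbut-3-en-2-yl)cyclohexa-2,5-dien-1-one (both C4a epimers)
Conditions: HF·pyridine, pyridine, THF, 0 °C to rt
Reagents that add atoms: none
Why: Fluoride-driven cleavage of the Si–O bond under buffered and weakly acidic conditions frees the carbinol without generating an alkoxide, so the quinol should be isolable and the MOM ethers, the alkenes and the C2–O bond remain intact.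

Step 13
Reactants: 23 the para-quinol with the free (S)-carbinol
Product: 27 (2S)-2-[3,4-bis(methoxymethoxy)-2,5-bis(3-methylbut-2-en-1-yl)phenyl]-6-(2-methylbut-3-en-2-yl)-3,4-dihydro-2H-chromen-7-ol, via cis-fused hydroxy enone 24 (not isolated), via C4a sulfamate ester 25 (not isolated), via keto tautomer 26 (not isolated)
Conditions: DBU (0.2 equiv), THF, rt; AcOH (0.2 equiv); Burgess reagent (Et3N+SO2N−CO2Me, 1.5 equiv), 50 °C
Reagents that add atoms: none
Why: DBU activates the C2 carbinol, whose oxygen adds reversibly to C8a, the β-carbon of the unsubstituted C8a=C8–C7=O arm, and protonation at C8 gives 24; once the base is neutralised the Burgess reagent esterifies the only hydroxyl left, the tertiary allylic one on C4a (25), the sulfamate nitrogen takes the C8a hydrogen through a cyclic syn (Ei) transition state, and 26 tautomerises at C8 to the phenol, so aromatisation makes the whole sequence irreversible. The closest known reaction types are the intramolecular oxa-Michael cyclisation of alcohol-bearing para-quinols to cis-fused bicyclic enones, the Burgess dehydration of tertiary alcohols and the dehydrative aromatisation of 4-hydroxycyclohex-2-enones, run here one after the other in one flask. Ring C closes in the 6-exo-trig mode, and because the three-carbon tether can reach C8a only from the face of ring A on which it stands at C4a, the fusion is cis, which places the C4a hydroxyl and the C8a hydrogen syn as the Ei step demands. No stereocentre of the product is made here: C4a and C8a are transient and become sp2, so both quinol epimers converge, and the C2–O bond is never broken, so the S configuration from step 9 is kept. The selectivity needed is between the two β-carbons C8a and C5, and it is secured by the 1,1-dimethylallyl group on C6, which shields C5, lowers the electrophilicity of its own enone arm and would be forced onto an sp3 carbon by attack there, while reversibility under DBU lets any addition at C5 revert.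

Step 14
Reactants: 27 the bis-MOM flavan
Product: 28 4-[(2S)-7-hydroxy-6-(2-methylbut-3-en-2-yl)-3,4-dihydro-2H-chromen-2-yl]-3,6-bis(3-methylbut-2-en-1-yl)benzene-1,2-diol (target)
Conditions: aq HCl (3 M, cat.), MeOH–THF, 40 °C, Ar
Reagents that add atoms: none
Why: Acid-catalysed acetal exchange with methanol cleaves the two aryl MOM ethers through their readily protonated acetal oxygens at an acidity and temperature at which prenyl groups ortho to phenols are known to persist and at which the much less basic O1–C2 aryl ether is not ionised, so the S configuration is kept.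

## Compound list

1 | methyl 3-(4-hydroxyphenyl)propanoate | COC(=O)CCc1ccc(O)cc1 | starting material
2 | prenyl bromide | CC(C)=CCBr | starting material
3 | methyl 3-{4-[(3-methylbut-2-en-1-yl)oxy]phenyl}propanoate | COC(=O)CCc1ccc(OCC=C(C)C)cc1 | intermediate
4 | ortho-dienone, methyl 3-[5-(2-methylbut-3-en-2-yl)-4-oxocyclohexa-1,5-dien-1-yl]propanoate | COC(=O)CCC1=CC(C(C)(C)C=C)C(=O)C=C1 | intermediate
5 | methyl 3-[4-hydroxy-3-(2-methylbut-3-en-2-yl)phenyl]propanoate | COC(=O)CCc1ccc(O)c(C(C)(C)C=C)c1 | intermediate
6 | 3-[4-hydroxy-3-(2-methylbut-3-en-2-yl)phenyl]-N-methoxy-N-methylpropanamide | CON(C)C(=O)CCc1ccc(O)c(C(C)(C)C=C)c1 | intermediate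
7 | 3,5-dibromo-2-hydroxybenzaldehyde | O=Cc1cc(Br)cc(Br)c1O | starting material
8 | 3,5-dibromo-2-hydroxyphenyl formate | O=COc1cc(Br)cc(Br)c1O | intermediate
9 | 3,5-dibromobenzene-1,2-diol | Oc1cc(Br)cc(Br)c1O | intermediate
10 | 1,5-dibromo-2,3-bis(methoxymethoxy)benzene | COCOc1cc(Br)cc(Br)c1OCOC | intermediate
11 | [5-bromo-2,3-bis(methoxymethoxy)phenyl]lithium | [Li]c1cc(Br)cc(OCOC)c1OCOC | intermediate
12 | 5-bromo-1,2-bis(methoxymethoxy)-3-(3-methylbut-2-en-1-yl)benzene | COCOc1cc(Br)cc(CC=C(C)C)c1OCOC | intermediate
13 | [6-bromo-2,3-bis(methoxymethoxy)-4-(3-methylbut-2-en-1-yl)phenyl]lithium | [Li]c1c(Br)cc(CC=C(C)C)c(OCOC)c1OCOC | intermediate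
14 | 1-bromo-3,4-bis(methoxymethoxy)-2,5-bis(3-methylbut-2-en-1-yl)benzene | Brc1cc(CC=C(C)C)c(OCOC)c(OCOC)c1CC=C(C)C | intermediate
15 | sodium phenoxide of 6 | [Na+].[O-]c1ccc(CCC(=O)N(C)OC)cc1C(C)(C)C=C | intermediate
16 | [3,4-bis(methoxymethoxy)-2,5-bis(3-methylbut-2-en-1-yl)phenyl]lithium | [Li]c1cc(CC=C(C)C)c(OCOC)c(OCOC)c1CC=C(C)C | intermediate
17 | tetrahedral lithium alkoxide from 15 and 16 | [Li+].[Na+].CON(C)C([O-])(CCc1ccc([O-])c(C(C)(C)C=C)c1)c1cc(CC=C(C)C)c(OCOC)c(OCOC)c1CC=C(C)C | intermediate
18 | 1-[3,4-bis(methoxymethoxy)-2,5-diprenylphenyl]-3-[4-hydroxy-3-(2-methylbut-3-en-2-yl)phenyl]propan-1-one | O=C(CCc1ccc(O)c(C(C)(C)C=C)c1)c1cc(CC=C(C)C)c(OCOC)c(OCOC)c1CC=C(C)C | intermediate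
19 | (S)-carbinol phenol | O[C@H](c1cc(CC=C(C)C)c(OCOC)c(OCOC)c1CC=C(C)C)CCc1ccc(O)c(C(C)(C)C=C)c1 | intermediate
20 | (S)-bis(tert-butyldimethylsilyl) ether of 19 | CC(C)(C)[Si](C)(C)O[C@H](c1cc(CC=C(C)C)c(OCOC)c(OCOC)c1CC=C(C)C)CCc1ccc(O[Si](C)(C)C(C)(C)C)c(C(C)(C)C=C)c1 | intermediate
21 | (S)-carbinol TBS ether with free phenol | CC(C)(C)[Si](C)(C)O[C@H](c1cc(CC=C(C)C)c(OCOC)c(OCOC)c1CC=C(C)C)CCc1ccc(O)c(C(C)(C)C=C)c1 | intermediate
22 | para-quinol, carbinol as TBS ether, both C4a epimers | CC(C)(C)[Si](C)(C)O[C@H](c1cc(CC=C(C)C)c(OCOC)c(OCOC)c1CC=C(C)C)CCC1(O)C=CC(=O)C(C(C)(C)C=C)=C1 | intermediate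
23 | para-quinol with free (S)-carbinol, both C4a epimers (key-step precursor) | O[C@H](c1cc(CC=C(C)C)c(OCOC)c(OCOC)c1CC=C(C)C)CCC1(O)C=CC(=O)C(C(C)(C)C=C)=C1 | intermediate
24 | (2S)-2-aryl-4a-hydroxy-6-(2-methylbut-3-en-2-yl)-2,3,4,4a,8,8a-hexahydro-7H-chromen-7-one, cis ring fusion, both cis pairs | O=C1CC2O[C@H](c3cc(CC=C(C)C)c(OCOC)c(OCOC)c3CC=C(C)C)CCC2(O)C=C1C(C)(C)C=C | intermediate
25 | C4a N-(methoxycarbonyl)sulfamate ester of 24 | O=C1CC2O[C@H](c3cc(CC=C(C)C)c(OCOC)c(OCOC)c3CC=C(C)C)CCC2(OS(=O)(=O)NC(=O)OC)C=C1C(C)(C)C=C | intermediate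
26 | keto tautomer, (2S)-2-aryl-6-(2-methylbut-3-en-2-yl)-2,3,4,8-tetrahydro-7H-chromen-7-one | C=CC(C)(C)C1=CC2=C(CC1=O)O[C@H](c1cc(CC=C(C)C)c(OCOC)c(OCOC)c1CC=C(C)C)CC2 | intermediate
27 | (2S)-3',4'-bis-MOM ether of the target (key-step product) | C=CC(C)(C)c1cc2c(cc1O)O[C@H](c1cc(CC=C(C)C)c(OCOC)c(OCOC)c1CC=C(C)C)CC2 | intermediate
28 | 4-[(2S)-7-hydroxy-6-(2-methylbut-3-en-2-yl)-3,4-dihydro-2H-chromen-2-yl]-3,6-bis(3-methylbut-2-en-1-yl)benzene-1,2-diol | C=CC(C)(C)c1cc2c(cc1O)O[C@H](c1cc(CC=C(C)C)c(O)c(O)c1CC=C(C)C)CC2 | target

## Step count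

- Total step count: 14.
- Longest linear sequence: 11 steps (7 to 28, steps 4–14). The ring A branch (steps 1–3) joins at step 8.

## Steps most likely to fail

**1. Step 13.**
- What may go wrong:
  - The oxa-Michael equilibrium may lie incompletely on the cyclised side, so the dehydrating agent meets a free carbinol. That would cause elimination at C2 or dehydration of the open quinol towards the side chain.
  - Retro-addition may occur during heating.
  - The liberated phenol may be sulfamoylated.
- Fallback: it sets out from 23 and comes back at 27. It replaces the thermal syn elimination by ionisation of a silylated dienol.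
  - After the DBU stage 24 is isolated and treated with Me3SiOTf/Et3N (CH2Cl2, −78 to 0 °C). This traps the ketone and the tertiary alcohol as the bis(trimethylsilyl) cross-conjugated dienol ether of 24 F1.
  - Catalytic pyridinium p-toluenesulfonate then ionises the doubly allylic C4a silyl ether, and loss of the C8a hydrogen gives the 7-O-trimethylsilyl flavan F2.
  - K2CO3 in MeOH releases 27.

**2. Step 11.**
- What may go wrong:
  - The silyl ether oxygen may capture C4a with loss of the silyl group (spirocyclisation).
  - Water may attack at the free ortho carbon.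
  - Oxidative phenol coupling may compete.
  - The lipophilic substrate may dissolve poorly in aqueous acetonitrile.
- Fallback: it sets out from 21 and comes back at 27. The solvent itself is used as the trapping nucleophile.
  - PhI(OAc)2 in MeOH at 0 °C should give the para-quinol methyl ether with silylated carbinol F3.
  - HF·pyridine frees the para-quinol methyl ether carbinol F4.
  - DBU closes ring C to the cis-fused 4a-methoxy enone F5.
  - Catalytic camphorsulfonic acid (toluene, 50 °C) promotes enolisation and loss of methanol, the alkoxy counterpart of the dehydrative aromatisation, to reach 27.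

**3. Step 2.**
- What may go wrong:
  - The allyl ether may cleave thermally.
  - The first-formed ortho-allylphenol may drift along the abnormal Claisen pathway.
  - The phenol may close onto the vinyl group on prolonged heating.
- Fallback: it sets out from 1 and comes back at 5. The C–C bond is made by cross-coupling.
  - NBS (MeCN, 0 °C) brominates one of the two equivalent ortho carbons to give methyl 3-(3-bromo-4-hydroxyphenyl)propanoate F6.
  - MOMCl/iPr2NEt gives methyl 3-[3-bromo-4-(methoxymethoxy)phenyl]propanoate F7.
  - A γ-selective Suzuki–Miyaura allylation with prenylboronic acid pinacol ester (Pd(OAc)2, 1,1'-bis(di-tert-butylphosphino)ferrocene, K3PO4, THF–H2O, 60 °C) joins the tertiary allyl terminus to the ring. The product is methyl 3-[4-(methoxymethoxy)-3-(2-methylbut-3-en-2-yl)phenyl]propanoate F8.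
  - HCl in MeOH returns 5.

## Further compounds

F1 | step 13 | bis(trimethylsilyl) cross-conjugated dienol ether of 24 | C[Si](C)(C)OC1=CC2O[C@H](c3cc(CC=C(C)C)c(OCOC)c(OCOC)c3CC=C(C)C)CCC2(O[Si](C)(C)C)C=C1C(C)(C)C=C
F2 | step 13 | 7-O-trimethylsilyl ether of 27 | C=CC(C)(C)c1cc2c(cc1O[Si](C)(C)C)O[C@H](c1cc(CC=C(C)C)c(OCOC)c(OCOC)c1CC=C(C)C)CC2
F3 | step 11 | para-quinol methyl ether with silylated (S)-carbinol | CC(C)(C)[Si](C)(C)O[C@H](c1cc(CC=C(C)C)c(OCOC)c(OCOC)c1CC=C(C)C)CCC1(OC)C=CC(=O)C(C(C)(C)C=C)=C1
F4 | step 11 | para-quinol methyl ether with free (S)-carbinol | O[C@H](c1cc(CC=C(C)C)c(OCOC)c(OCOC)c1CC=C(C)C)CCC1(OC)C=CC(=O)C(C(C)(C)C=C)=C1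
F5 | step 11 | cis-fused 4a-methoxy enone | O=C1CC2O[C@H](c3cc(CC=C(C)C)c(OCOC)c(OCOC)c3CC=C(C)C)CCC2(OC)C=C1C(C)(C)C=C
F6 | step 2 | methyl 3-(3-bromo-4-hydroxyphenyl)propanoate | COC(=O)CCc1ccc(O)c(Br)c1
F7 | step 2 | methyl 3-[3-bromo-4-(methoxymethoxy)phenyl]propanoate | COC(=O)CCc1ccc(OCOC)c(Br)c1
F8 | step 2 | methyl 3-[4-(methoxymethoxy)-3-(2-methylbut-3-en-2-yl)phenyl]propanoate | COC(=O)CCc1ccc(OCOC)c(C(C)(C)C=C)c1
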